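**Strategy**

Everything rests on cutting the pyranone at C4–C5 and O1–C2, so that its C3–CH2–aryl link is never made by a coupling. The route exploits the fact that the aromatic C2' hydroxyl oxygen and pyranone C2 are connected through C2', C1', the bridge CH2 and C3: tied together as an aryl ester they form a six-membered lactone, so C2, C3 and the bridge enter as the 3,4-dihydrocoumarin-3-carbonyl chloride 13. In a single operation 13 C-acylates the enol silane of pentan-3-one and the new enol oxygen opens the lactone, which closes the pyranone ring, frees the C2' phenol and delivers the target. Acid chloride 13 is built from phloroglucinol in six steps.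

Key step: step 8

Remark: locants are pyranone O1–C6 and aryl C1' (bridge), C2' (OH), C3' (acyl), C4' (OH), C5' (prenyl), C6' (OMe); the given structures were checked and need no correction; 12, 13 and 17 are C3-epimer mixtures and 15 may hold some E isomer, all of which become sp2 in step 8; the C7 hydroxyl of 13 is left free because it is chelated to the ketone and flanked on both sides, and 13 is made without HCl and used at once in solution.

**Route**

Step 1
Reactants: 1 phloroglucinol; 2 (R)-2-methylbutanoic acid
Product: 4 (2R)-2-methyl-1-(2,4,6-trihydroxyphenyl)butan-1-one, via (R)-2-methylbutanoyl chloride 3 (not isolated)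
Conditions: 2, (COCl)2, cat. DMF, CH2Cl2, 0 °C → rt; then 1, AlCl3, PhNO2/CH2Cl2, 0 → 35 °C; aq. HCl work-up
Reagents that add atoms: none
Why: Friedel–Crafts C-acylation of the triply activated ring should stop after one acyl group because the aryl ketone deactivates the ring, and the acid chloride is made and used without base at low temperature so that the (R) centre carried in from 2 is not enolised.

Step 2
Reactants: 4 (2R)-2-methyl-1-(2,4,6-trihydroxyphenyl)butan-1-one
Product: 5 (2R)-1-(2,6-dihydroxy-4-methoxyphenyl)-2-methylbutan-1-one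
Conditions: Me2SO4 (1.0 equiv), K2CO3 (1.0 equiv), acetone, rt
Reagents that add atoms: dimethyl sulfate, COS(=O)(=O)OC
Why: Williamson O-methylation should occur first at the 4-hydroxyl, which is para to the ketone, the most acidic (vinylogous acid) and not chelated to the carbonyl, whereas the two ortho hydroxyls are hydrogen-bonded and react later.

Step 3
Reactants: 5 (2R)-1-(2,6-dihydroxy-4-methoxyphenyl)-2-methylbutan-1-one
Product: 6 (2R)-1-[2,6-dihydroxy-4-methoxy-3-(3-methylbut-2-en-1-yl)phenyl]-2-methylbutan-1-one
Conditions: prenyl bromide (0.9 equiv), DBU, THF, 0 °C → rt; unreacted 5 recycled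
Reagents that add atoms: prenyl bromide (1-bromo-3-methylbut-2-ene), CC(C)=CCBr
Why: ortho C-alkylation of the ambident phenoxide, the usual direct C-prenylation of acylphloroglucinols, should place the allyl group on one of the two equivalent ring carbons between OH and OMe, and a slight deficit of bromide limits double alkylation.

Step 4
Reactants: 6 (2R)-1-[2,6-dihydroxy-4-methoxy-3-(3-methylbut-2-en-1-yl)phenyl]-2-methylbutan-1-one
Product: 8 2,4-dihydroxy-6-methoxy-3-[(2R)-2-methylbutanoyl]-5-(3-methylbut-2-en-1-yl)benzaldehyde, via aryl iminium chloride 7 (not isolated)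
Conditions: POCl3/DMF (preformed), MeCN, 0 °C → rt; then aq. NaOAc, rt
Reagents that add atoms: N,N-dimethylformamide, CN(C)C=O; water, O
Why: Vilsmeier–Haack formylation should attack the single free ring carbon, which is ortho or para to three oxygen donors, at low temperature, and the acetate-buffered hydrolysis of iminium 7 keeps the medium too weakly acidic to cyclise the ortho-prenyl phenol.

Step 5
Reactants: 8 2,4-dihydroxy-6-methoxy-3-[(2R)-2-methylbutanoyl]-5-(3-methylbut-2-en-1-yl)benzaldehyde; 9 Meldrum's acid
Product: 12 7-hydroxy-5-methoxy-8-[(2R)-2-methylbutanoyl]-6-(3-methylbut-2-en-1-yl)-2-oxochromane-3-carboxylic acid (both C3 epimers), via arylidene Meldrum's acid 10 (not isolated), via benzyl Meldrum's acid 11 (not isolated)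
Conditions: Hantzsch ester (diethyl 2,6-dimethyl-1,4-dihydropyridine-3,5-dicarboxylate, 1.1 equiv), L-proline (20 mol %), CH2Cl2, rt; then toluene, 70 °C
Reagents that add atoms: none
Why: Knoevenagel condensation gives the strongly electrophilic arylidene 10, which the Hantzsch ester reduces by hydride transfer (three-component reductive alkylation), and on warming the only hydroxyl ortho to the new CH2 opens the Meldrum's acid with loss of acetone to give the aryl lactone and the free acid, the new C3 centre being uncontrolled and erased in step 8.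

Step 6
Reactants: 12 7-hydroxy-5-methoxy-8-[(2R)-2-methylbutanoyl]-6-(3-methylbut-2-en-1-yl)-2-oxochromane-3-carboxylic acid
Product: 13 7-hydroxy-5-methoxy-8-[(2R)-2-methylbutanoyl]-6-(3-methylbut-2-en-1-yl)-2-oxochromane-3-carbonyl chloride (both C3 epimers; used at once as its CH2Cl2 solution)
Conditions: 1-chloro-N,N,2-trimethylprop-1-en-1-amine (1.05 equiv), CH2Cl2, 0 °C → rt
Reagents that add atoms: 1-chloro-N,N,2-trimethylprop-1-en-1-amine (Ghosez reagent), CC(C)=C(Cl)N(C)C
Why: acid chloride formation with an α-chloroenamine proceeds through an acyloxyiminium ion and gives only a neutral amide and no free HCl, so the prenyl group, the chelated phenol and the aryl lactone should be untouched.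

Step 7
Reactants: 14 pentan-3-one
Product: 15 (Z)-3-(trimethylsilyloxy)pent-2-ene
Conditions: TMSOTf, Et3N, Et2O, 0 °C → rt; distillation
Reagents that add atoms: trimethylsilyl trifluoromethanesulfonate, C[Si](C)(C)OS(=O)(=O)C(F)(F)F
Why: soft enolisation and O-silylation of the symmetrical ketone is a standard silyl enol ether synthesis that should give mainly the Z isomer, and the geometry is irrelevant because this carbon becomes sp2 in step 8.

Step 8
Reactants: 13 7-hydroxy-5-methoxy-8-[(2R)-2-methylbutanoyl]-6-(3-methylbut-2-en-1-yl)-2-oxochromane-3-carbonyl chloride; 15 (Z)-3-(trimethylsilyloxy)pent-2-ene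
Product: 18 6-ethyl-4-hydroxy-3-{[2,4-dihydroxy-6-methoxy-3-[(2R)-2-methylbutanoyl]-5-(3-methylbut-2-en-1-yl)phenyl]methyl}-5-methyl-2H-pyran-2-one (target), via acylketene 16 (not isolated), via diketo lactone 17 (not isolated)
Conditions: 15 (3 equiv), 2,6-lutidine (2.5 equiv, added slowly), CH2Cl2, −40 °C → rt, then 40 °C; 10% aq. citric acid work-up
Reagents that add atoms: none
Why: Proposed new method: 2,6-lutidine removes HCl from the doubly activated C3–H acid chloride to give the aryloxycarbonyl ketene 16 (or the chloride reacts directly), whose ketene carbon is attacked by the nucleophilic carbon of enol silane 15 with loss of the silyl group, forming the C4–C5 bond and diketo lactone 17; the enol oxygen of the ethyl ketone then adds to the aryl lactone carbonyl and the tetrahedral intermediate expels the chelated phenoxide, forming O1–C2. The closest known reaction types are the 4-hydroxy-2-pyranone syntheses from silyl enol ethers with malonyl dichlorides and from ketones with activated aryl malonates. The one ring closes by 6-exo-trig addition–elimination at the lactone carbonyl, and an elimination to an acylketene followed by oxa-6π closure from 17 would give the same ring. No stereocentre is created, since lactone C3 and the enol silane carbon both end sp2 (so the C3 epimers and the enol geometry converge), and the (R) side-chain centre is not exposed to anything stronger than a pyridine base. The step needs C- over O-acylation of the enol silane and capture of the ketene by the enol silane and not by the C7 phenol; the excess of 15, the slow release of the ketene and the chelated, doubly flanked phenol should secure this, and the stable vinylogous-acid pyranone drives the lactone opening.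

**Compound list**

1 | phloroglucinol | Oc1cc(O)cc(O)c1 | starting material
2 | (R)-2-methylbutanoic acid | CC[C@@H](C)C(=O)O | starting material
3 | (R)-2-methylbutanoyl chloride | CC[C@@H](C)C(=O)Cl | intermediate
4 | (2R)-2-methyl-1-(2,4,6-trihydroxyphenyl)butan-1-one | CC[C@@H](C)C(=O)c1c(O)cc(O)cc1O | intermediate
5 | (2R)-1-(2,6-dihydroxy-4-methoxyphenyl)-2-methylbutan-1-one | CC[C@@H](C)C(=O)c1c(O)cc(OC)cc1O | intermediate
6 | (2R)-1-[2,6-dihydroxy-4-methoxy-3-(3-methylbut-2-en-1-yl)phenyl]-2-methylbutan-1-one | CC[C@@H](C)C(=O)c1c(O)cc(OC)c(CC=C(C)C)c1O | intermediate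
7 | N-{[2,4-dihydroxy-6-methoxy-3-[(2R)-2-methylbutanoyl]-5-(3-methylbut-2-en-1-yl)phenyl]methylidene}-N-methylmethanaminium chloride | C[N+](C)=Cc1c(O)c(C(=O)[C@H](C)CC)c(O)c(CC=C(C)C)c1OC.[Cl-] | intermediate
8 | 2,4-dihydroxy-6-methoxy-3-[(2R)-2-methylbutanoyl]-5-(3-methylbut-2-en-1-yl)benzaldehyde | O=Cc1c(O)c(C(=O)[C@H](C)CC)c(O)c(CC=C(C)C)c1OC | intermediate
9 | Meldrum's acid (2,2-dimethyl-1,3-dioxane-4,6-dione) | CC1(C)OC(=O)CC(=O)O1 | starting material
10 | 5-{[2,4-dihydroxy-6-methoxy-3-[(2R)-2-methylbutanoyl]-5-(3-methylbut-2-en-1-yl)phenyl]methylidene}-2,2-dimethyl-1,3-dioxane-4,6-dione | CC1(C)OC(=O)C(=Cc2c(O)c(C(=O)[C@H](C)CC)c(O)c(CC=C(C)C)c2OC)C(=O)O1 | intermediate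
11 | 5-{[2,4-dihydroxy-6-methoxy-3-[(2R)-2-methylbutanoyl]-5-(3-methylbut-2-en-1-yl)phenyl]methyl}-2,2-dimethyl-1,3-dioxane-4,6-dione | CC1(C)OC(=O)C(Cc2c(O)c(C(=O)[C@H](C)CC)c(O)c(CC=C(C)C)c2OC)C(=O)O1 | intermediate
12 | 7-hydroxy-5-methoxy-8-[(2R)-2-methylbutanoyl]-6-(3-methylbut-2-en-1-yl)-2-oxochromane-3-carboxylic acid (C3 epimer mixture) | OC(=O)C1Cc2c(OC)c(CC=C(C)C)c(O)c(C(=O)[C@H](C)CC)c2OC1=O | intermediate
13 | 7-hydroxy-5-methoxy-8-[(2R)-2-methylbutanoyl]-6-(3-methylbut-2-en-1-yl)-2-oxochromane-3-carbonyl chloride (C3 epimer mixture) | ClC(=O)C1Cc2c(OC)c(CC=C(C)C)c(O)c(C(=O)[C@H](C)CC)c2OC1=O | intermediate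
14 | pentan-3-one | CCC(=O)CC | starting material
15 | (Z)-3-(trimethylsilyloxy)pent-2-ene | C/C=C(/CC)O[Si](C)(C)C | intermediate
16 | 7-hydroxy-5-methoxy-8-[(2R)-2-methylbutanoyl]-6-(3-methylbut-2-en-1-yl)-3-(oxomethylidene)chroman-2-one | O=C=C1Cc2c(OC)c(CC=C(C)C)c(O)c(C(=O)[C@H](C)CC)c2OC1=O | intermediate
17 | 7-hydroxy-5-methoxy-8-[(2R)-2-methylbutanoyl]-6-(3-methylbut-2-en-1-yl)-3-(2-methyl-3-oxopentanoyl)chroman-2-one (stereoisomer and tautomer mixture) | CCC(=O)C(C)C(=O)C1Cc2c(OC)c(CC=C(C)C)c(O)c(C(=O)[C@H](C)CC)c2OC1=O | intermediate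
18 | 6-ethyl-4-hydroxy-3-{[2,4-dihydroxy-6-methoxy-3-[(2R)-2-methylbutanoyl]-5-(3-methylbut-2-en-1-yl)phenyl]methyl}-5-methyl-2H-pyran-2-one | CCc1oc(=O)c(Cc2c(O)c(C(=O)[C@H](C)CC)c(O)c(CC=C(C)C)c2OC)c(O)c1C | target

**Step count**

Total step count: 8.
Longest linear sequence: 7 steps (steps 1–6 and 8, from phloroglucinol 1); step 7 is a one-step side branch.

**Steps most likely to fail**

1. Step 8. The acylketene may be captured by the free phenol of a second molecule or dimerise, the enol silane may be acylated at oxygen, or the ring may close through the lactone carbonyl oxygen instead of the ketone enol oxygen. The fallback uses the established aminomethyl bridge construction and sets out from ketone 6 and enol silane 15. Compound 15 and malonyl dichloride (Et2O, −78 °C → rt) should give 6-ethyl-4-hydroxy-5-methyl-2H-pyran-2-one F1 by the known silyl enol ether/malonyl dichloride pyranone synthesis. Treating F1 with dimethylmethylideneammonium iodide (MeCN, rt) should give the Mannich base 3-[(dimethylamino)methyl]-6-ethyl-4-hydroxy-5-methyl-2H-pyran-2-one F2. Warming F2 with 6 (MeCN, 60 °C) expels dimethylamine to form 6-ethyl-5-methyl-3-methylidene-2H-pyran-2,4(3H)-dione F3, which alkylates the one free ring carbon of 6 and so returns to the route at target 18. The price of this fallback is possible formation of symmetrical methylene-bridged by-products.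

2. Step 5. Arylidene 10 may lactonise before hydride transfer reaches it, or the malonic half ester may decarboxylate during the thermal lactonisation. The fallback accepts the early lactonisation and sets out from aldehyde 8. Compound 8 and Meldrum's acid 9 with piperidinium acetate in EtOH at rt should give 7-hydroxy-5-methoxy-8-[(2R)-2-methylbutanoyl]-6-(3-methylbut-2-en-1-yl)-2-oxo-2H-chromene-3-carboxylic acid F4, the classical coumarin-3-carboxylic acid synthesis. The activated C3=C4 bond of F4 is then reduced separately by conjugate hydride addition with NaBH4 (THF/MeOH, 0 °C), returning to the route at acid 12.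

3. Step 4. Acid released during formylation or iminium hydrolysis may cyclise the ortho-prenyl phenol to a dimethylchroman or add HCl to the alkene. The fallback inverts the order so that no prenyl group sees the Vilsmeier conditions, and sets out from 5. Vilsmeier–Haack formylation of 5 should give 2,4-dihydroxy-6-methoxy-3-[(2R)-2-methylbutanoyl]benzaldehyde F5, mono-formylation being self-limiting. C-prenylation of F5 (prenyl bromide, 10% aq. KOH, 0 °C) at its single free ring carbon then returns to the route at aldehyde 8.

**Further compounds**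

F1 | step 8 | 6-ethyl-4-hydroxy-5-methyl-2H-pyran-2-one | CCc1oc(=O)cc(O)c1C
F2 | step 8 | 3-[(dimethylamino)methyl]-6-ethyl-4-hydroxy-5-methyl-2H-pyran-2-one | CCc1oc(=O)c(CN(C)C)c(O)c1C
F3 | step 8 | 6-ethyl-5-methyl-3-methylidene-2H-pyran-2,4(3H)-dione | CCC1=C(C)C(=O)C(=C)C(=O)O1
F4 | step 5 | 7-hydroxy-5-methoxy-8-[(2R)-2-methylbutanoyl]-6-(3-methylbut-2-en-1-yl)-2-oxo-2H-chromene-3-carboxylic acid | OC(=O)C1=Cc2c(OC)c(CC=C(C)C)c(O)c(C(=O)[C@H](C)CC)c2OC1=O
F5 | step 4 | 2,4-dihydroxy-6-methoxy-3-[(2R)-2-methylbutanoyl]benzaldehyde | O=Cc1c(O)c(C(=O)[C@H](C)CC)c(O)cc1OC
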